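L still sitting in the second phase at 6.0 h is reagent that has done nothing, so I first ask how much of it crosses. L enters the first phase as G. There G joins Z to give Z.G, or turns to E. Z.G turns to D, or meets a second Z to give Z.Z.G.

Z 0.15 M; L 1.00 equiv; time 6.0 h; volume of the second phase over the first 0.50

- a species is counted by the Z in it: one Z.Z.G counts as two
- in the second phase: L; everything else is in the first
- charges count per volume of the first phase; a concentration in a rate is the amount of a species over the volume of its own phase; every rate counts per litre of the first phase
- run time (flask): 6.0 h

- amount of Z.G at 6.0 h, in percent of the Z charged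
- the change that raises the amount of Z.G at 6.0 h, in percent of the Z charged most ("none" if none brings more than 2 percentage points) (cedar / alder / none)
- amount of Z.G at 6.0 h, in percent of the Z charged, after cedar

    Z.G ⇌ D (K1 = 2.2, k1 = 1.12 × 10⁻⁴ s⁻¹)
    Z + Z.G → Z.Z.G (k2 = 2.53 × 10⁻⁴ M⁻¹ s⁻¹)
    Z + G → Z.G (k3 = 0.00170 M⁻¹ s⁻¹)
    G ⇌ L, rate k4*([G] - [L]/K4) per volume of the first phase (K4 = 2.01, k4 = 3.75 × 10⁻⁵ s⁻¹)
    G ⇌ E (K5 = 0.878, k5 = 1.05 × 10⁻⁴ s⁻¹)

I neglect the return of G to L in the delivery. L then empties at a constant of 0.134 h⁻¹, the transfer coefficient over the partition ratio and the volume ratio. By 6.0 h, the delivered share is 55.3% of the L charged. I spread that delivery evenly over the run and call it the feed.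

With Z held at its charge, the part of G that meets Z is 64.2%, against transfer and turning to E. Counting step 1 forward, Z.G drains at a pseudo-first-order constant of 0.540 h⁻¹. That gives a half-life of 1.28 h, shorter than the run. So I expect control to pass from elapsed time to a balance, and I put Z.G near the balance level, the feed times the share over the drain constant: 0.0164 M.

Delivered equivalents, share, balance level in percent of Z:

- flask: 0.553, 64.2%, 11.0%
- cedar: 1.11, 64.2%, 21.9%
- alder: 0.800, 58.6%, 14.5%

I read down the first column. Cedar delivers twice what the flask delivers. By this reckoning alder delivers less than cedar. In the second column, alder's share is smaller than the flask's. I commit to cedar.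

The forecast gives 14.6% for the flask, cedar as the best change and 23.5% after it, saying that “slow transfer from L holds G near 13 mM”. The simulation gives 14.3% for the flask and 25.1% after cedar, which gains 11 percentage points against 4.6 points for alder.

At 6.00 h the flask makes Z.G 1.19 times as fast as it uses it, each step taken net, and Z.G and D relax with a half-life of 1.18 h, short against the run. The flask's Z.G lies 3.3 points above my balance level, which counts step 1 forward. In the neighbour flask with 0.037 M of Z, the delivered share stays 55.3% and the same rule gives 6.46%, while that flask holds 8.46%.

The constants used here stand for no real mixture; the result is computed.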